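**Assumption:** (2S)-(−)-homoeriodictyol is bought as the enantiopure natural flavanone, and its ee is confirmed by chiral HPLC on receipt.

## Retrosynthetic overview

- All three rings and the C2 stereocentre are bought intact in (2S)-homoeriodictyol (1); no ring is formed and no stereocentre is created.
- The only bond to make is C5'–C1'' (aryl–prenyl, ortho to the 4'-OH). It is disconnected to the B-ring phenoxyl radical of 1 and a prenyl radical from prenyl bromide (2), giving the target (3).
- Both radicals are generated by one visible-light photocatalyst in a redox-neutral cycle. No protecting groups are used: site selectivity comes from the weakest O–H bond (4'-OH of the guaiacol ring).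
- Conditions stay neutral and base-poor so the flavanone cannot ring-open and racemise.

## Route

**Step 1**

Reactants: 1, (2S)-homoeriodictyol [(2S)-5,7-dihydroxy-2-(4-hydroxy-3-methoxyphenyl)chroman-4-one]; 2, prenyl bromide (1-bromo-3-methylbut-2-ene, 2.5 equiv, added in two portions)

Product: 3, (2S)-5,7-dihydroxy-2-[4-hydroxy-3-methoxy-5-(3-methylbut-2-en-1-yl)phenyl]chroman-4-one (target)

Conditions: [Ir(ppy)2(dtbbpy)]PF6 (2 mol %), 2,6-lutidine (2 equiv), degassed MeCN (0.05 M), 450 nm LEDs, 20 °C, Ar, ca. 14 h, stopped at ~70 % conversion; pH 5 citrate work-up; SiO2 (hexanes/EtOAc + 0.5 % AcOH)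

Reagents that add atoms: prenyl bromide, CC(C)=CCBr

Why: Proposed new method: a redox-neutral photoredox phenoxyl/prenyl radical–radical cross-coupling (net ortho C–H prenylation of a free phenol), in which excited Ir(III) (E* ≈ +0.66 V vs SCE) with 2,6-lutidine removes H• by concerted PCET only from the weakest O–H bond of 1 (4'-OH, estimated BDFE ≈ 84–85 kcal/mol, against ≥ 90 for the acyl-conjugated 7-OH and chelated 5-OH; effective BDFE of the Ir*/lutidine pair ≈ 89), the resulting Ir(II) (−1.51 V) cleaves 2 to Br⁻ and the neutral prenyl radical (which, unlike a prenyl cation, does not attack the nucleophilic A ring), and this radical couples through its unhindered CH2 terminus at C5', the only spin-bearing ring carbon still carrying H, after which lutidine-catalysed tautomerisation of the dienone gives the phenol irreversibly; the closest known reactions are the in-cage ArO•/prenyl• recombination of the photo-Claisen [1,3] shift, PCET activation of phenols by Ir photocatalysts, and photoredox reduction of allylic bromides; no stereocentre is formed, and C2 keeps its purchased (S) configuration because no 4'-phenolate or C3 enolate is generated and neither 1 nor 3 absorbs at 450 nm.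

Expected outcome and checks:
- Estimated yield 30–40 % of 3 (about 50 % based on recovered 1). These figures are projections, not measured values.
- Expected by-products: the isomeric 4'-O-prenyl ether, the 5',5'-dehydrodimer of 1, and volatile prenyl dimer.
- Confirm C5' attachment by HMBC (H-1'' to C4'/C5'/C6').
- Confirm ee of 3 and of recovered 1 by chiral HPLC.
- Run a dark control to confirm there is no thermal 7-O-alkylation.

## Compound list

1 | (2S)-homoeriodictyol | COc1cc([C@@H]2CC(=O)c3c(O)cc(O)cc3O2)ccc1O | starting material

2 | prenyl bromide (1-bromo-3-methylbut-2-ene) | CC(C)=CCBr | starting material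

3 | (2S)-5,7-dihydroxy-2-[4-hydroxy-3-methoxy-5-(3-methylbut-2-en-1-yl)phenyl]chroman-4-one | COc1cc([C@@H]2CC(=O)c3c(O)cc(O)cc3O2)cc(CC=C(C)C)c1O | target

## Summary

Total step count: 1

Longest linear sequence: 1

Steps most likely to fail: the route has a single step, so there is one entry rather than three.

**Step 1 (the proposed new step).** Failure modes, in order of likelihood:
- O- rather than C5'-coupling of the radical pair, giving the 4'-O-prenyl ether.
- Phenoxyl homodimerisation or over-prenylation of 3, which is why conversion is limited to ~70 %.
- Slow thermal 7-O-alkylation if the base is too strong.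
- Partial loss of ee through a transient quinone methide.

Fallback (known chemistry, sigmatropic instead of radical coupling):
1. Selective 7-O-MOM protection of 1 (MOMCl, i-Pr2NEt, CH2Cl2, 0 °C).
2. 4'-O-(1,1-dimethylpropargyl) ether formation (2-methylbut-3-yn-2-yl trifluoroacetate, cat. CuCl2, DBU, MeCN, 0 °C). This is the only basic step; check ee after it.
3. Lindlar semihydrogenation to the 1,1-dimethylallyl ether.
4. Thermal aromatic Claisen [3,3] rearrangement (PhNEt2, ~125 °C), which delivers the normal prenyl group to C5' because C3' is blocked by OMe.
5. MOM removal (3 M HCl, MeOH, 40 °C) to give 3.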